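**Plan**

1. Retrosynthesis: the three phenols are traced back to O-benzyl ethers and the ring OCH2 (C5) to a menthyloxy acetal. The C4–CH2(vanillyl) bond and the C3–CH2(aryl) bond are then cut in one operation, leaving a 2-aryl-1,3-dithiane (benzylic carbanion equivalent), a γ-alkoxybutenolide and a benzylic bromide.
2. Enabling feature: in the γ-butyrolactone ring (O1, C2, C3, C4, C5), C4 is β and C3 is α to the C2 carbonyl, so the ring is a reduced butenolide. A C3=C4 double bond makes C4 an acceptor and, after addition, C3 an enolate donor; C5 at the acetal oxidation level can carry a removable stereocontrol group.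
3. Forward: the five-membered ring is bought preformed as (5R)-5-menthyloxy-2(5H)-furanone. Lithiated O-benzylvanillin dithiane is joined to C4 and 2,4-bis(benzyloxy)-3-methoxybenzyl bromide to C3 in the same flask. C–S hydrogenolysis, reduction of C5 to CH2 and O-debenzylation finish the route.
4. Stereochemistry: the (5R) acetal centre sends the carbanion to the opposite ring face (C4 = R). The new C4 group sends the bromide anti (C3 = R, 3,4-trans). The acetal centre is then erased.

Key step: step 6

Remark: (5R)-5-[(1R,2S,5R)-menthyloxy]furan-2(5H)-one and 2-methoxyresorcinol are taken as purchasable; the former is otherwise made from furfural by photo-oxygenation and acetalisation with (−)-menthol.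

**Route**

Step 1
Reactants: 1 4-(benzyloxy)-3-methoxybenzaldehyde (O-benzylvanillin)
Product: 2 2-[4-(benzyloxy)-3-methoxyphenyl]-1,3-dithiane
Conditions: HS(CH2)3SH, BF3·OEt2 (cat.), CH2Cl2, 0 °C → rt
Reagents that add atoms: 1,3-propanedithiol, SCCCS
Why: Lewis-acid-catalysed dithioacetalisation of an aryl aldehyde is fast at 0 °C, should leave the aryl benzyl ether intact, and turns the formyl carbon into a benzylic carbanion precursor (umpolung) without creating a stereocentre.

Step 2
Reactants: 3 2-methoxybenzene-1,3-diol (2-methoxyresorcinol)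
Product: 4 1,3-bis(benzyloxy)-2-methoxybenzene
Conditions: BnBr, K2CO3, DMF, 60 °C
Reagents that add atoms: benzyl bromide, BrCc1ccccc1
Why: Williamson ether synthesis on both phenols should give the bis-benzyl ether; no stereocentre is formed.

Step 3
Reactants: 4 1,3-bis(benzyloxy)-2-methoxybenzene
Product: 5 2,4-bis(benzyloxy)-3-methoxybenzaldehyde
Conditions: POCl3, DMF, 0 → 70 °C; then ice/H2O
Reagents that add atoms: N,N-dimethylformamide, CN(C)C=O (formyl carbon); water, O (formyl oxygen, on hydrolysis of the iminium salt)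
Why: Vilsmeier–Haack formylation should go to C4, the position ortho to one benzyloxy group and para to the other, as 1,2,3-trialkoxybenzenes give 2,3,4-trialkoxybenzaldehydes.

Step 4
Reactants: 5 2,4-bis(benzyloxy)-3-methoxybenzaldehyde
Product: 6 [2,4-bis(benzyloxy)-3-methoxyphenyl]methanol
Conditions: NaBH4, MeOH/THF, 0 °C
Reagents that add atoms: none
Why: Borohydride reduction of an aryl aldehyde to the benzylic alcohol is chemoselective in the presence of the ethers.

Step 5
Reactants: 6 [2,4-bis(benzyloxy)-3-methoxyphenyl]methanol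
Product: 7 1,3-bis(benzyloxy)-4-(bromomethyl)-2-methoxybenzene (2,4-bis(benzyloxy)-3-methoxybenzyl bromide)
Conditions: PBr3, Et2O, 0 °C; used at once without chromatography
Reagents that add atoms: phosphorus tribromide, BrP(Br)Br
Why: Bromination of a benzylic alcohol with PBr3 (bromide displacement on the phosphite ester) is standard for 2,3,4-trialkoxybenzyl alcohols; the ionisation-prone bromide is therefore made cold and used directly.

Step 6
Reactants: 2 2-[4-(benzyloxy)-3-methoxyphenyl]-1,3-dithiane; 8 (5R)-5-[(1R,2S,5R)-menthyloxy]furan-2(5H)-one; 7 2,4-bis(benzyloxy)-3-methoxybenzyl bromide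
Product: 11 (3R,4R,5R)-3-[2,4-bis(benzyloxy)-3-methoxybenzyl]-4-{2-[4-(benzyloxy)-3-methoxyphenyl]-1,3-dithian-2-yl}-5-[(1R,2S,5R)-menthyloxy]dihydrofuran-2(3H)-one, via lithiated dithiane 9 (not isolated), via lithium enolate 10 (not isolated)
Conditions: 2, n-BuLi, THF, −78 → −20 °C; 8, THF, −78 °C; then 7, DMPU, −78 °C → rt
Reagents that add atoms: none
Why: n-BuLi removes the C2–H of dithiane 2 to give the sulfur-stabilised benzylic carbanion 9, which adds in conjugate fashion to C4 of butenolide 8 (forming the aryl-C–C4 bond) to give lithium enolate 10, and this is C-benzylated at C3 by bromide 7 in an SN2 step. The closest known reaction type is the tandem three-component conjugate addition–enolate alkylation of 2-lithio-2-aryl-1,3-dithianes with γ-alkoxybutenolides. No ring is closed: the five-membered lactone ring is carried over intact from 8. The new C4 centre is set by the C5 menthyloxy group of 8, which blocks one face of the flat butenolide so that 9 enters anti to it (4R), and the new C3 centre is set by the bulky dithianyl group just installed at C4, which sends the bromide to the opposite face (3R, 3,4-trans). The step needs 1,4- over 1,2-addition, which the delocalised soft thioacetal anion and the unhindered ring-locked enoate should secure, and C-alkylation without proton transfer, which DMPU activation of the lithium enolate and the high SN2 reactivity of the benzylic bromide should secure.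

Step 7
Reactants: 11 (3R,4R,5R)-dithianyl adduct
Product: 12 (3R,4R,5R)-3-[2,4-bis(benzyloxy)-3-methoxybenzyl]-4-[4-(benzyloxy)-3-methoxybenzyl]-5-[(1R,2S,5R)-menthyloxy]dihydrofuran-2(3H)-one
Conditions: Raney Ni (W-2, acetone-deactivated), EtOH/THF, rt → 50 °C
Reagents that add atoms: none
Why: Raney Ni hydrogenolysis of the two C–S bonds (Mozingo-type desulfurisation) turns the dithiane carbon into the benzylic CH2; deactivated nickel at mild temperature should spare the aryl benzyl ethers, and no stereocentre is touched.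

Step 8
Reactants: 12 (3R,4R,5R)-dibenzyl menthyloxy lactone
Product: 15 (3R,4R)-3-[2,4-bis(benzyloxy)-3-methoxybenzyl]-4-[4-(benzyloxy)-3-methoxybenzyl]dihydrofuran-2(3H)-one, via formyl acid 13 (not isolated), via hydroxy acid 14 (not isolated)
Conditions: NaBH4, KOH, EtOH/H2O, 0 °C → rt; then 2 M HCl (pH 2), rt
Reagents that add atoms: potassium hydroxide, [K+].[OH-] (its oxygen enters the carboxylate and can remain as the lactone carbonyl oxygen after relactonisation)
Why: Hydroxide opens the acyloxy acetal to the carboxylate and the C5 aldehyde with release of menthol, borohydride should trap the aldehyde as the primary alcohol before the adjacent C4 centre can epimerise, and acidification recloses the γ-lactone (saponification/reduction/lactonisation), so the auxiliary centre is erased while C3 and C4 stay R,R.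

Step 9
Reactants: 15 (3R,4R)-tris-O-benzyl lactone
Product: 16 (3R,4R)-3-(2,4-dihydroxy-3-methoxybenzyl)-4-(4-hydroxy-3-methoxybenzyl)dihydrofuran-2(3H)-one
Conditions: H2 (1 atm), 10% Pd/C, EtOAc/MeOH, rt
Reagents that add atoms: none
Why: Hydrogenolysis of the three aryl benzyl ethers over palladium on carbon under neutral conditions should free the phenols without touching the lactone or either stereocentre; the 2-hydroxyl is unmasked only here so that it cannot compete in the lactonisation of step 8.

**Compound list**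

1 | 4-(benzyloxy)-3-methoxybenzaldehyde | COc1cc(C=O)ccc1OCc1ccccc1 | starting material
2 | 2-[4-(benzyloxy)-3-methoxyphenyl]-1,3-dithiane | COc1cc(C2SCCCS2)ccc1OCc1ccccc1 | intermediate
3 | 2-methoxybenzene-1,3-diol | COc1c(O)cccc1O | starting material
4 | 1,3-bis(benzyloxy)-2-methoxybenzene | COc1c(OCc2ccccc2)cccc1OCc1ccccc1 | intermediate
5 | 2,4-bis(benzyloxy)-3-methoxybenzaldehyde | O=Cc1ccc(OCc2ccccc2)c(OC)c1OCc1ccccc1 | intermediate
6 | [2,4-bis(benzyloxy)-3-methoxyphenyl]methanol | OCc1ccc(OCc2ccccc2)c(OC)c1OCc1ccccc1 | intermediate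
7 | 1,3-bis(benzyloxy)-4-(bromomethyl)-2-methoxybenzene | BrCc1ccc(OCc2ccccc2)c(OC)c1OCc1ccccc1 | intermediate
8 | (5R)-5-{[(1R,2S,5R)-5-methyl-2-(propan-2-yl)cyclohexyl]oxy}furan-2(5H)-one | O=C1C=C[C@H](O[C@@H]2C[C@H](C)CC[C@H]2C(C)C)O1 | starting material
9 | 2-lithio-2-[4-(benzyloxy)-3-methoxyphenyl]-1,3-dithiane | [Li]C1(c2ccc(OCc3ccccc3)c(OC)c2)SCCCS1 | intermediate
10 | lithium enolate of (4R,5R)-4-{2-[4-(benzyloxy)-3-methoxyphenyl]-1,3-dithian-2-yl}-5-[(1R,2S,5R)-menthyloxy]dihydrofuran-2(3H)-one | [Li]OC1=C[C@@H](C2(c3ccc(OCc4ccccc4)c(OC)c3)SCCCS2)[C@H](O[C@@H]2C[C@H](C)CC[C@H]2C(C)C)O1 | intermediate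
11 | (3R,4R,5R)-3-[2,4-bis(benzyloxy)-3-methoxybenzyl]-4-{2-[4-(benzyloxy)-3-methoxyphenyl]-1,3-dithian-2-yl}-5-[(1R,2S,5R)-menthyloxy]dihydrofuran-2(3H)-one | O=C1O[C@@H](O[C@@H]2C[C@H](C)CC[C@H]2C(C)C)[C@H](C2(c3ccc(OCc4ccccc4)c(OC)c3)SCCCS2)[C@H]1Cc1ccc(OCc2ccccc2)c(OC)c1OCc1ccccc1 | intermediate
12 | (3R,4R,5R)-3-[2,4-bis(benzyloxy)-3-methoxybenzyl]-4-[4-(benzyloxy)-3-methoxybenzyl]-5-[(1R,2S,5R)-menthyloxy]dihydrofuran-2(3H)-one | O=C1O[C@@H](O[C@@H]2C[C@H](C)CC[C@H]2C(C)C)[C@H](Cc2ccc(OCc3ccccc3)c(OC)c2)[C@H]1Cc1ccc(OCc2ccccc2)c(OC)c1OCc1ccccc1 | intermediate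
13 | (2R,3R)-2-[2,4-bis(benzyloxy)-3-methoxybenzyl]-3-[4-(benzyloxy)-3-methoxybenzyl]-4-oxobutanoic acid (potassium carboxylate in the flask) | OC(=O)[C@H](Cc1ccc(OCc2ccccc2)c(OC)c1OCc1ccccc1)[C@H](C=O)Cc1ccc(OCc2ccccc2)c(OC)c1 | intermediate
14 | (2R,3R)-2-[2,4-bis(benzyloxy)-3-methoxybenzyl]-3-[4-(benzyloxy)-3-methoxybenzyl]-4-hydroxybutanoic acid (potassium carboxylate until acidified) | OC(=O)[C@H](Cc1ccc(OCc2ccccc2)c(OC)c1OCc1ccccc1)[C@H](CO)Cc1ccc(OCc2ccccc2)c(OC)c1 | intermediate
15 | (3R,4R)-3-[2,4-bis(benzyloxy)-3-methoxybenzyl]-4-[4-(benzyloxy)-3-methoxybenzyl]dihydrofuran-2(3H)-one | O=C1OC[C@H](Cc2ccc(OCc3ccccc3)c(OC)c2)[C@H]1Cc1ccc(OCc2ccccc2)c(OC)c1OCc1ccccc1 | intermediate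
16 | (3R,4R)-3-(2,4-dihydroxy-3-methoxybenzyl)-4-(4-hydroxy-3-methoxybenzyl)dihydrofuran-2(3H)-one | COc1cc(C[C@H]2COC(=O)[C@@H]2Cc2ccc(O)c(OC)c2O)ccc1O | target

**Step count and risks**

Total steps: 9. Longest linear sequence: 8 steps (3 → 4 → 5 → 6 → 7 → 11 → 12 → 15 → 16; steps 2, 3, 4, 5, 6, 7, 8, 9).

Steps most likely to fail:

1. Step 6. The hindered enolate may be quenched by proton transfer, or the ionisation-prone bromide may self-condense faster than it C-alkylates, so that the C3 benzyl group is not introduced. Fallback: this sets out from enolate 10 (made from 2 and 8 as in step 6) and uses aldehyde 5 in place of bromide 7, which also makes steps 4 and 5 unnecessary. The tandem conjugate addition–aldol reaction should give the 3,4-trans β-hydroxy adduct (3S,4R,5R)-3-{[2,4-bis(benzyloxy)-3-methoxyphenyl](hydroxy)methyl}-4-{2-[4-(benzyloxy)-3-methoxyphenyl]-1,3-dithian-2-yl}-5-menthyloxydihydrofuran-2(3H)-one F1 as a mixture of carbinol epimers. Ionic hydrogenation of this doubly alkoxy-activated benzylic alcohol (Et3SiH, CF3CO2H, CH2Cl2, −20 °C) should remove the hydroxyl and rejoin the route at 11.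

2. Step 7. Hydrogenolysis of the O-benzyl ethers may compete with C–S cleavage, or desulfurisation of the hindered quaternary dithiane may stall, giving mixtures of partly deprotected material. Fallback: this sets out from 11 and makes the over-reduction the intended event. Excess Raney Ni (W-2) under H2 in refluxing EtOH, completed if needed by H2 over 10% Pd/C once sulfur is gone, should cleave the C–S and all three O-benzyl bonds to give the triphenol acetal (3R,4R,5R)-3-(2,4-dihydroxy-3-methoxybenzyl)-4-(4-hydroxy-3-methoxybenzyl)-5-menthyloxydihydrofuran-2(3H)-one F2. Treatment with NaBH4/KOH and then HCl as in step 8 should pass through the triphenol formyl acid F3 and the triphenol hydroxy acid F4 and close to the γ-lactone, rejoining the route at 16.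

3. Step 8. The C4 centre may epimerise through enolisation of the transient aldehyde under KOH before hydride capture, or relactonisation may be incomplete. Fallback: this sets out from 12 and separates unmasking from reduction. Acid hydrolysis of the menthyl acetal (2 M HCl, dioxane, 60 °C) should give the pseudo-acid (3R,4R)-3-[2,4-bis(benzyloxy)-3-methoxybenzyl]-4-[4-(benzyloxy)-3-methoxybenzyl]-5-hydroxydihydrofuran-2(3H)-one F5 as an anomeric mixture. NaBH4 in EtOH at 0 °C without added hydroxide should reduce its ring-chain tautomeric aldehyde and rejoin the route at hydroxy acid 14, which lactonises to 15 on acidification.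

**Further compounds**

F1 | step 6 | (3S,4R,5R)-3-{[2,4-bis(benzyloxy)-3-methoxyphenyl](hydroxy)methyl}-4-{2-[4-(benzyloxy)-3-methoxyphenyl]-1,3-dithian-2-yl}-5-[(1R,2S,5R)-menthyloxy]dihydrofuran-2(3H)-one (carbinol epimers) | O=C1O[C@@H](O[C@@H]2C[C@H](C)CC[C@H]2C(C)C)[C@H](C2(c3ccc(OCc4ccccc4)c(OC)c3)SCCCS2)[C@H]1C(O)c1ccc(OCc2ccccc2)c(OC)c1OCc1ccccc1
F2 | step 7 | (3R,4R,5R)-3-(2,4-dihydroxy-3-methoxybenzyl)-4-(4-hydroxy-3-methoxybenzyl)-5-[(1R,2S,5R)-menthyloxy]dihydrofuran-2(3H)-one | O=C1O[C@@H](O[C@@H]2C[C@H](C)CC[C@H]2C(C)C)[C@H](Cc2ccc(O)c(OC)c2)[C@H]1Cc1ccc(O)c(OC)c1O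
F3 | step 7 | (2R,3R)-2-(2,4-dihydroxy-3-methoxybenzyl)-3-(4-hydroxy-3-methoxybenzyl)-4-oxobutanoic acid | OC(=O)[C@H](Cc1ccc(O)c(OC)c1O)[C@H](C=O)Cc1ccc(O)c(OC)c1
F4 | step 7 | (2R,3R)-2-(2,4-dihydroxy-3-methoxybenzyl)-4-hydroxy-3-(4-hydroxy-3-methoxybenzyl)butanoic acid | OC(=O)[C@H](Cc1ccc(O)c(OC)c1O)[C@H](CO)Cc1ccc(O)c(OC)c1
F5 | step 8 | (3R,4R)-3-[2,4-bis(benzyloxy)-3-methoxybenzyl]-4-[4-(benzyloxy)-3-methoxybenzyl]-5-hydroxydihydrofuran-2(3H)-one (anomeric mixture) | O=C1OC(O)[C@H](Cc2ccc(OCc3ccccc3)c(OC)c2)[C@H]1Cc1ccc(OCc2ccccc2)c(OC)c1OCc1ccccc1
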